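**Strategy.** Numbering the chain C1 (on the methoxycatechol ring, ArA) to C7 (on the 4-hydroxyphenyl ring, ArB), the route rests on disconnecting the C5–O bond: C5 is allylic to C7, the benzylic carbon on ArB, and 1,3 to the C3 carbinol. A Re(VII)-catalysed 1,3-hydroxyl shift from C7 to C5, run in the presence of benzaldehyde dimethyl acetal, should in one operation form the C5–O bond, close a 1,3-dioxane across O3/O5 and set C5 syn to the single preset centre C3. The precursor is an (E)-hept-2-ene-1,5-diol, (R) at the homoallylic carbinol and unselective at the benzylic one, with all three phenols as benzyl ethers.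

Key step: step 8

Remark: in protected intermediates ArA = 3,4-bis(benzyloxy)-5-methoxyphenyl and ArB = 4-(benzyloxy)phenyl; chain atoms keep the target numbering C1–C7.
Assumption: the all-cis (all-equatorial) benzylidene acetal is taken as the thermodynamic sink of step 8; the C5 descriptor later changes from R to S only because saturating C6=C7 alters the CIP ranking, not the geometry.

**Step 1**
Reactants: 1 3,4-dihydroxy-5-methoxybenzaldehyde
Product: 2 3,4-bis(benzyloxy)-5-methoxybenzaldehyde
Conditions: BnBr (2.4 equiv), K2CO3, DMF, 60 °C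
Reagents that add atoms: benzyl bromide, BrCc1ccccc1
Why: Williamson ether synthesis alkylates both phenols under carbonate, and benzyl ethers are chosen because they should survive every later step and leave together with the acetal in the final hydrogenolysis.

**Step 2**
Reactants: 2 3,4-bis(benzyloxy)-5-methoxybenzaldehyde
Product: 3 methyl (E)-3-(ArA)prop-2-enoate
Conditions: Ph3P=CHCO2Me, toluene, 90 °C
Reagents that add atoms: methyl (triphenylphosphoranylidene)acetate, COC(=O)C=P(c1ccccc1)(c1ccccc1)c1ccccc1
Why: Wittig olefination with a stabilised ylide should give the (E)-cinnamate cleanly from an electron-rich benzaldehyde.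

**Step 3**
Reactants: 3 methyl (E)-3-(ArA)prop-2-enoate
Product: 4 methyl 3-(ArA)propanoate
Conditions: NiCl2·6H2O (0.2 equiv), NaBH4, MeOH/THF, 0 °C
Reagents that add atoms: none
Why: Nickel boride conjugate reduction saturates the cinnamate C=C bond while leaving benzyl ethers and the ester untouched, and the methyl ester in methanol avoids transesterification mixtures.

**Step 4**
Reactants: 4 methyl 3-(ArA)propanoate
Product: 5 3-(ArA)propanal
Conditions: DIBAL-H (1.1 equiv), CH2Cl2, −78 °C; MeOH, aq. Rochelle salt
Reagents that add atoms: none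
Why: DIBAL-H half-reduction stops at the aldehyde because the tetrahedral aluminium hemiacetal persists at −78 °C and collapses only on work-up.

**Step 5**
Reactants: 5 3-(ArA)propanal
Product: 7 (R)-1-(ArA)hex-5-en-3-ol, via diisopinocampheylborinate ester 6 (not isolated)
Conditions: (−)-Ipc2BOMe, allylMgBr, Et2O, 0 °C to rt, Mg salts filtered off; 5, Et2O, −100 °C; 3 M NaOH, 30% H2O2, rt
Reagents that add atoms: allylmagnesium bromide, C=CC[Mg]Br, whose allyl group is passed to boron to give the B-allyldiisopinocampheylborane of the (+)-α-pinene series (dIpc2B-allyl), C=CCB([C@@H]1C[C@@H]2C[C@H]([C@H]1C)C2(C)C)[C@@H]1C[C@@H]2C[C@H]([C@H]1C)C2(C)C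
Why: Brown asymmetric allylboration, in which the closed chair transition state of the (+)-α-pinene-derived reagent should deliver allyl to the Si face of the unbranched aldehyde and so set C3 as (R), after which alkaline peroxide cleaves borinate 6.

**Step 6**
Reactants: 8 4-(benzyloxy)benzaldehyde
Product: 9 rac-1-(ArB)prop-2-en-1-ol
Conditions: CH2=CHMgBr, THF, 0 °C; H2O quench
Reagents that add atoms: vinylmagnesium bromide, C=C[Mg]Br
Why: 1,2-Addition of a vinyl Grignard reagent to an aromatic aldehyde, the racemate being sufficient because this carbinol centre is erased in step 8.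

**Step 7**
Reactants: 7 (R)-1-(ArA)hex-5-en-3-ol; 9 rac-1-(ArB)prop-2-en-1-ol
Product: 10 (5R,E)-7-(ArA)-1-(ArB)hept-2-ene-1,5-diol (both C1 epimers; C1 = target C7)
Conditions: Hoveyda–Grubbs II (5 mol%), 9 (3 equiv), CH2Cl2, 40 °C
Reagents that add atoms: none
Why: Olefin cross-metathesis of a reactive homoallylic alcohol with an excess of a slower secondary allylic alcohol should favour the (E)-cross product, and neither alkene geometry nor the benzylic configuration needs control because both converge in step 8.

**Step 8**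
Reactants: 10 (5R,E)-7-(ArA)-1-(ArB)hept-2-ene-1,5-diol; 11 benzaldehyde dimethyl acetal
Product: 13 all-cis (4R,6R)-4-[2-(ArA)ethyl]-6-[(E)-2-(ArB)ethenyl]-2-phenyl-1,3-dioxane, via transposed hept-1-ene-3,5-diol 12 (not isolated)
Conditions: Re2O7 (5 mol%), PhCH(OMe)2 (2 equiv), CH2Cl2, 0 °C to rt
Reagents that add atoms: none
Why: The Re(VII) oxo species esterifies the C7 allylic hydroxyl and the perrhenate migrates through a chair-like six-membered [3,3] transition state (with an ion-pair limit for this p-alkoxybenzylic system), moving oxygen from C7 to C5 and the alkene to C6=C7, every step being reversible. The closest known reaction type is the Re(VII)-oxo-catalysed 1,3-transposition of allylic alcohols in which a neighbouring hydroxyl traps the transposed isomer as a cyclic acetal. The 1,3-dioxane closes by acid-catalysed transacetalisation of O3 and O5 with the dimethyl acetal, the second C–O bond arising from attack of the free hydroxyl on the oxocarbenium ion of the mixed acetal (a reversible, formally 6-endo-trig closure) that only the transposed 1,3-diol can undergo without strain. The new C5 centre is controlled by the fixed (R)-C3 centre, since reversible cleavage and re-formation of the allylic C5–O bond lets the anti isomer drain into the 4,6-diequatorial chair, and the acetal carbon takes the configuration with equatorial phenyl for the same thermodynamic reason. The step needs regioselectivity (oxygen at C5, not C7) and 1,3-syn diastereoselectivity; the first is secured by conjugation of the new alkene with ArB together with the six-membered acetal, the second by the all-equatorial chair, so both C7 epimers and any Z-alkene should converge on one product.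

**Step 9**
Reactants: 13 all-cis (4R,6R)-4-[2-(ArA)ethyl]-6-[(E)-2-(ArB)ethenyl]-2-phenyl-1,3-dioxane
Product: 14 all-cis (4R,6S)-4-[2-(ArA)ethyl]-6-[2-(ArB)ethyl]-2-phenyl-1,3-dioxane
Conditions: 2-nitrobenzenesulfonyl hydrazide (NBSH, excess in portions), Et3N, CH2Cl2, rt
Reagents that add atoms: none
Why: Diimide reduction transfers H2 to the styrene in a concerted syn fashion under mildly basic conditions, sparing the benzyl ethers and the allylic C5–O bond that a palladium catalyst could hydrogenolyse, and C5 is renamed (S) by CIP ranking alone.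

**Step 10**
Reactants: 14 all-cis (4R,6S)-4-[2-(ArA)ethyl]-6-[2-(ArB)ethyl]-2-phenyl-1,3-dioxane
Product: 15 (3R,5S)-1-(3,4-dihydroxy-5-methoxyphenyl)-7-(4-hydroxyphenyl)heptane-3,5-diol
Conditions: H2 (1 atm), 10% Pd/C, EtOAc/MeOH, rt
Reagents that add atoms: none
Why: Catalytic hydrogenolysis cleaves the three benzyl ethers and the benzylidene acetal at their benzylic C–O bonds in one operation, the C3 and C5 carbinol bonds being no longer allylic or benzylic and therefore retained.

**Compound list**
1 | 3,4-dihydroxy-5-methoxybenzaldehyde | COc1cc(C=O)cc(O)c1O | starting material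
2 | 3,4-bis(benzyloxy)-5-methoxybenzaldehyde | COc1cc(C=O)cc(OCc2ccccc2)c1OCc1ccccc1 | intermediate
3 | methyl (E)-3-[3,4-bis(benzyloxy)-5-methoxyphenyl]prop-2-enoate | COc1cc(/C=C/C(=O)OC)cc(OCc2ccccc2)c1OCc1ccccc1 | intermediate
4 | methyl 3-[3,4-bis(benzyloxy)-5-methoxyphenyl]propanoate | COc1cc(CCC(=O)OC)cc(OCc2ccccc2)c1OCc1ccccc1 | intermediate
5 | 3-[3,4-bis(benzyloxy)-5-methoxyphenyl]propanal | COc1cc(CCC=O)cc(OCc2ccccc2)c1OCc1ccccc1 | intermediate
6 | (R)-1-[3,4-bis(benzyloxy)-5-methoxyphenyl]hex-5-en-3-yl bis[(1R,2S,3R,5R)-isopinocampheyl]borinate, formed in the flask | COc1cc(CC[C@H](CC=C)OB([C@@H]2C[C@@H]3C[C@H]([C@H]2C)C3(C)C)[C@@H]2C[C@@H]3C[C@H]([C@H]2C)C3(C)C)cc(OCc2ccccc2)c1OCc1ccccc1 | intermediate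
7 | (R)-1-[3,4-bis(benzyloxy)-5-methoxyphenyl]hex-5-en-3-ol | COc1cc(CC[C@@H](O)CC=C)cc(OCc2ccccc2)c1OCc1ccccc1 | intermediate
8 | 4-(benzyloxy)benzaldehyde | O=Cc1ccc(OCc2ccccc2)cc1 | starting material
9 | rac-1-[4-(benzyloxy)phenyl]prop-2-en-1-ol | C=CC(O)c1ccc(OCc2ccccc2)cc1 | intermediate
10 | (5R,E)-7-[3,4-bis(benzyloxy)-5-methoxyphenyl]-1-[4-(benzyloxy)phenyl]hept-2-ene-1,5-diol, both C1 epimers | COc1cc(CC[C@@H](O)C/C=C/C(O)c2ccc(OCc3ccccc3)cc2)cc(OCc2ccccc2)c1OCc1ccccc1 | intermediate
11 | benzaldehyde dimethyl acetal | COC(OC)c1ccccc1 | starting material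
12 | (5R,E)-7-[3,4-bis(benzyloxy)-5-methoxyphenyl]-1-[4-(benzyloxy)phenyl]hept-1-ene-3,5-diol, interconverting C3 epimers, formed in the flask | COc1cc(CC[C@@H](O)CC(O)/C=C/c2ccc(OCc3ccccc3)cc2)cc(OCc2ccccc2)c1OCc1ccccc1 | intermediate
13 | (4R,6R)-4-{2-[3,4-bis(benzyloxy)-5-methoxyphenyl]ethyl}-6-{(E)-2-[4-(benzyloxy)phenyl]ethenyl}-2-phenyl-1,3-dioxane, 2-phenyl cis to both other substituents | COc1cc(CC[C@@H]2C[C@H](/C=C/c3ccc(OCc4ccccc4)cc3)O[C@H](c3ccccc3)O2)cc(OCc2ccccc2)c1OCc1ccccc1 | intermediate
14 | (4R,6S)-4-{2-[3,4-bis(benzyloxy)-5-methoxyphenyl]ethyl}-6-{2-[4-(benzyloxy)phenyl]ethyl}-2-phenyl-1,3-dioxane, 2-phenyl cis to both other substituents | COc1cc(CC[C@@H]2C[C@H](CCc3ccc(OCc4ccccc4)cc3)O[C@H](c3ccccc3)O2)cc(OCc2ccccc2)c1OCc1ccccc1 | intermediate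
15 | (3R,5S)-1-(3,4-dihydroxy-5-methoxyphenyl)-7-(4-hydroxyphenyl)heptane-3,5-diol | COc1cc(CC[C@@H](O)C[C@@H](O)CCc2ccc(O)cc2)cc(O)c1O | target

**Step count.** Total: 10 steps. Longest linear sequence: 9 steps (steps 1–5 and 7–10); step 6 is a one-step side branch.

**Steps most likely to fail**

1. Step 8. The doubly activated (allylic and p-alkoxybenzylic) positions may ionise irreversibly instead of equilibrating: proton loss to a conjugated diene, capture of the cation by O3 or by the electron-rich ArA ring, or incomplete drainage of the anti acetal. The fallback uses known chemistry and delivers oxygen to C5 by conjugate addition instead of transposition. Setting out from 10, MnO2 in CH2Cl2 should oxidise only the allylic benzylic hydroxyl to the (R,E)-5-hydroxy enone F1. Base-mediated hemiacetal formation with benzaldehyde followed by intramolecular oxa-Michael addition (PhCHO, KOtBu, THF, 0 °C) should give the all-cis benzylidene acetal ketone F2 under thermodynamic control. NaBH4 should give the benzylic carbinol F3, and its dehydration (Martin sulfurane, CH2Cl2) should deliver the styrene, returning to the route at 13.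

2. Step 7. Ruthenium-hydride isomerisation of the aryl vinyl carbinol to its ethyl ketone, homodimerisation of 7, or slow turnover of the hindered, acid-labile partner may erode the cross-coupling. The fallback introduces the aryl group as a nucleophile instead of by metathesis. From 7, cross-metathesis with crotonaldehyde (Hoveyda–Grubbs II, CH2Cl2, 40 °C) should give the (R,E)-5-hydroxy enal F4. 1,2-Addition of 4-(benzyloxy)phenylmagnesium bromide (2.2 equiv, from 1-(benzyloxy)-4-bromobenzene; THF, −78 °C) should then give 10, where the route is rejoined.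

3. Step 5. Facial selectivity with an unbranched aldehyde may be insufficient, and the minor enantiomer cannot be purged later because C5 is set relative to C3. The fallback resolves an epoxide instead of relying on reagent-controlled allylation. From 5, Corey–Chaykovsky methylenation (Me3S+ I−, NaH, DMSO/THF) should give the racemic epoxide F5. Hydrolytic kinetic resolution with (R,R)-(salen)Co(III)OAc and 0.55 equiv of water should leave the (R)-epoxide F6 while the (S)-enantiomer is removed as its diol. Copper-catalysed opening at the terminal carbon with vinylmagnesium bromide (CuI, THF, −40 °C) should give 7, where the route is rejoined.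

**Further compounds**
F1 | step 8 | (R,E)-7-[3,4-bis(benzyloxy)-5-methoxyphenyl]-1-[4-(benzyloxy)phenyl]-5-hydroxyhept-2-en-1-one | COc1cc(CC[C@@H](O)C/C=C/C(=O)c2ccc(OCc3ccccc3)cc2)cc(OCc2ccccc2)c1OCc1ccccc1
F2 | step 8 | 2-(all-cis-6-{2-[3,4-bis(benzyloxy)-5-methoxyphenyl]ethyl}-2-phenyl-1,3-dioxan-4-yl)-1-[4-(benzyloxy)phenyl]ethan-1-one | COc1cc(CC[C@@H]2C[C@H](CC(=O)c3ccc(OCc4ccccc4)cc3)O[C@H](c3ccccc3)O2)cc(OCc2ccccc2)c1OCc1ccccc1
F3 | step 8 | 2-(all-cis-6-{2-[3,4-bis(benzyloxy)-5-methoxyphenyl]ethyl}-2-phenyl-1,3-dioxan-4-yl)-1-[4-(benzyloxy)phenyl]ethan-1-ol, carbinol epimers | COc1cc(CC[C@@H]2C[C@H](CC(O)c3ccc(OCc4ccccc4)cc3)O[C@H](c3ccccc3)O2)cc(OCc2ccccc2)c1OCc1ccccc1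
F4 | step 7 | (R,E)-7-[3,4-bis(benzyloxy)-5-methoxyphenyl]-5-hydroxyhept-2-enal | COc1cc(CC[C@@H](O)C/C=C/C=O)cc(OCc2ccccc2)c1OCc1ccccc1
F5 | step 5 | rac-2-{2-[3,4-bis(benzyloxy)-5-methoxyphenyl]ethyl}oxirane | COc1cc(CCC2CO2)cc(OCc2ccccc2)c1OCc1ccccc1
F6 | step 5 | (R)-2-{2-[3,4-bis(benzyloxy)-5-methoxyphenyl]ethyl}oxirane | COc1cc(CC[C@@H]2CO2)cc(OCc2ccccc2)c1OCc1ccccc1
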